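**Retrosynthetic overview**
Target 23 ← Mitsunobu esterification with inversion at C-4 of syn-diol 21 ← titanocene radical opening of 3a,4-epoxide 20 (sets H-3a) ← isopropyl addition, hydroxyl-directed epoxidation and Corey–Bakshi–Shibata reduction, back to bicyclic enone 15.
Key disconnection C-3–C-3a: the five-membered ring (C-1, C-2, C-3, C-3a, C-8a) is closed last, by palladium-catalysed addition of the C-3a alkenyl triflate of 13 across its own nitrile, whose carbon becomes C-3.
Enabling feature: C-3a of the seven-membered ring lies between quaternary C-8a and CH2-4, so ketone 12 gives one enol triflate only, the alkenylpalladium has no β-hydrogen, and the C3a=C4 bond that survives ring closure is the handle for H-3a and O-4.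
Quaternary C-8a ← asymmetric Michael addition of the (R)-1-phenylethanamine imine of cycloheptenone 7 to acrylonitrile.
Ring order: seven-membered ring first (step 3, 5-exo-dig alkoxide addition then Claisen ring expansion of acyclic alkynol 5), five-membered ring second (step 6).

Key step: step 6

Assumption: the imine of (R)-1-phenylethanamine is taken to direct acrylonitrile to the enamine face that gives the (R)-configured quaternary carbon, as its 2-methylcycloalkanone analogues do; compounds 5 to 7 are racemic and their stereocentres are erased later.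

Step 1
Reactants: 1 pent-3-yn-1-ol
Product: 2 5-bromopent-2-yne
Conditions: CBr4, PPh3, CH2Cl2, 0 °C
Reagents that add atoms: carbon tetrabromide, BrC(Br)(Br)Br
Why: Appel reaction, in which bromide displaces the alkoxyphosphonium ion at the primary carbon under neutral conditions that leave the internal alkyne untouched.

Step 2
Reactants: 2 5-bromopent-2-yne, 3 but-3-en-2-one
Product: 5 3-methyloct-1-en-6-yn-3-ol, via pent-3-ynylmagnesium bromide 4 (not isolated)
Conditions: Mg, THF; then CeCl3, 3, THF, −78 °C
Reagents that add atoms: but-3-en-2-one (3), CC(=O)C=C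
Why: Grignard 1,2-addition to the ketone carbonyl, which CeCl3 favours over conjugate addition; the tertiary carbinol forms as a racemate, which is sufficient because this centre becomes trigonal in step 3.

Step 3
Reactants: 5 3-methyloct-1-en-6-yn-3-ol
Product: 7 2,5-dimethylcyclohept-4-en-1-one, via enol ether 6 (not isolated)
Conditions: MeLi (10 mol %), phenetole, 150 → 200 °C, sealed tube
Reagents that add atoms: none
Why: Tandem reaction of a known type: the lithium alkoxide adds 5-exo-dig and anti across the alkyne to the (Z)-2-alkylidene-5-vinyloxolane 6, whose allyl vinyl ether unit undergoes Claisen [3,3] rearrangement with two-carbon ring expansion, so that the seven-membered ring, its trisubstituted C=C and the methyl group on it are in place (the C-2 centre is racemic and is erased in step 4).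

Step 4
Reactants: 7 2,5-dimethylcyclohept-4-en-1-one, 8 (R)-1-phenylethanamine, 9 acrylonitrile
Product: 12 3-[(1R)-1,4-dimethyl-7-oxocyclohept-3-en-1-yl]propanenitrile, via imine 10 (not isolated), via adduct imine 11 (not isolated)
Conditions: 8, p-toluenesulfonic acid (cat.), toluene, reflux, −H2O; then 9, THF, 40 °C; then 20% aq. AcOH, rt
Reagents that add atoms: acrylonitrile (9), C=CC#N; water, O
Why: Asymmetric Michael addition of a chiral imine: the more substituted secondary enamine tautomer of 10 should add to acrylonitrile through a compact aza-ene-like transition state on the face away from the phenyl group of the auxiliary, which creates the quaternary carbon (later C-8a) regioselectively at the methyl-bearing α-carbon with R configuration, and acid hydrolysis returns the amine.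

Step 5
Reactants: 12 3-[(1R)-1,4-dimethyl-7-oxocyclohept-3-en-1-yl]propanenitrile
Product: 13 (7R)-7-(2-cyanoethyl)-4,7-dimethylcyclohepta-1,4-dien-1-yl trifluoromethanesulfonate
Conditions: KN(SiMe3)2, THF, −78 °C; then PhNTf2, −78 → 0 °C
Reagents that add atoms: N-phenylbis(trifluoromethanesulfonimide), O=S(=O)(N(c1ccccc1)S(=O)(=O)C(F)(F)F)C(F)(F)F
Why: Enol triflate formation: the ketone is more acidic than the nitrile and can enolize only toward its CH2 because the other α-carbon is quaternary, so O-triflation of the single potassium enolate should give one regioisomer.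

Step 6
Reactants: 13 (7R)-7-(2-cyanoethyl)-4,7-dimethylcyclohepta-1,4-dien-1-yl trifluoromethanesulfonate
Product: 15 (8aR)-6,8a-dimethyl-2,5,8,8a-tetrahydroazulen-3(1H)-one, via ketimine 14 (not isolated)
Conditions: Pd(OAc)2 (10 mol %), dppp, Et3N, DMF/H2O (9:1), 100 °C
Reagents that add atoms: water, O
Why: Zerovalent palladium inserts into the C3a–O bond of the alkenyl triflate, the cationic alkenylpalladium binds the tethered nitrile and adds across C≡N to an N-palladated ketimine, water protonates this to ketimine 14, which hydrolyses to the enone, and triethylamine returns divalent palladium to the zerovalent state. The closest known reaction type is the palladium-catalysed cyclization of 2-iodoaryl- and 2-haloalkenyl-alkanenitriles to indanones and cyclopentenones (intramolecular carbopalladation of a nitrile). The five-membered ring (C-1, C-2, C-3, C-3a, C-8a) is closed in the 5-exo-dig mode by attack of C-3a on the nitrile carbon, which becomes the C-3 carbonyl. No stereocentre is formed: C-3a is kept trigonal on purpose, because ring closure onto a tetrahedral C-3a from the chain on C-8a could only give the cis ring fusion, whereas the surviving C3a=C4 enone lets H-3a and O-4 be set afterwards from the C-3 carbinol. The selectivity needed is nitrile insertion ahead of β-hydride elimination, Heck insertion and reduction of the alkenylpalladium; the substrate secures it because the metal-bearing C-3a has no β-hydrogen (C-8a is quaternary, C-4 is trigonal), the only other alkene (C6=C7) could be reached only through a four-membered ring, and the geminal substituents on C-8a hold the cyanoethyl chain close to the metal.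

Step 7
Reactants: 15 (8aR)-6,8a-dimethyl-2,5,8,8a-tetrahydroazulen-3(1H)-one
Product: 16 (3S,8aR)-6,8a-dimethyl-1,2,3,5,8,8a-hexahydroazulen-3-ol
Conditions: (R)-2-methyl-CBS-oxazaborolidine [(3aR)-1-methyl-3,3-diphenyltetrahydro-1H,3H-pyrrolo[1,2-c][1,3,2]oxazaborole] (20 mol %), catecholborane, toluene, −78 °C
Reagents that add atoms: none
Why: Corey–Bakshi–Shibata reduction: 1,2-hydride delivery under catalyst control, with alkenyl carbon C-3a as the large and CH2-2 as the small substituent, so that the (R)-oxazaborolidine should give the 3S alcohol (hydroxyl cis to the 8a-methyl group), while catecholborane at low temperature leaves the isolated alkene alone.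

Step 8
Reactants: 16 (3S,8aR)-6,8a-dimethyl-1,2,3,5,8,8a-hexahydroazulen-3-ol
Product: 17 (3S,3aR,4R,8aR)-3a,4-epoxy-6,8a-dimethyl-1,2,3,3a,4,5,8,8a-octahydroazulen-3-ol
Conditions: VO(acac)2 (5 mol %), t-BuOOH, CH2Cl2, 0 °C → rt
Reagents that add atoms: tert-butyl hydroperoxide, CC(C)(C)OO
Why: Hydroxyl-directed epoxidation: the vanadium alkoxide of the allylic alcohol should deliver the peroxide oxygen to C3a=C4 on the face of the 3-hydroxyl group and not touch the isolated C6=C7 bond, which sets C-3a and C-4 with the oxygen cis to the 8a-methyl group.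

Step 9
Reactants: 17 (3S,3aR,4R,8aR)-3a,4-epoxy-6,8a-dimethyl-1,2,3,3a,4,5,8,8a-octahydroazulen-3-ol
Product: 18 (3aS,4R,8aR)-3a,4-epoxy-6,8a-dimethyl-2,3a,4,5,8,8a-hexahydroazulen-3(1H)-one
Conditions: Dess–Martin periodinane, NaHCO3, CH2Cl2, 0 °C → rt
Reagents that add atoms: none
Why: Dess–Martin oxidation of the secondary alcohol under buffered conditions; the neighbouring C-3a is fully substituted, so no centre can epimerize.

Step 10
Reactants: 18 (3aS,4R,8aR)-3a,4-epoxy-6,8a-dimethyl-2,3a,4,5,8,8a-hexahydroazulen-3(1H)-one, 19 isopropylmagnesium chloride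
Product: 20 (3R,3aS,4R,8aR)-3a,4-epoxy-6,8a-dimethyl-3-(propan-2-yl)-1,2,3,3a,4,5,8,8a-octahydroazulen-3-ol
Conditions: 19, CeCl3, THF, −78 °C
Reagents that add atoms: isopropylmagnesium chloride (19), CC(C)[Mg]Cl
Why: Organocerium 1,2-addition (low basicity, no enolization): the isopropyl group should enter anti to the C3a–O bond of the spiro-epoxide (Felkin–Anh, away from the epoxide oxygen and the 8a-methyl group), which places the new tertiary hydroxyl cis to the epoxide oxygen (3R).

Step 11
Reactants: 20 (3R,3aS,4R,8aR)-3a,4-epoxy-6,8a-dimethyl-3-(propan-2-yl)-1,2,3,3a,4,5,8,8a-octahydroazulen-3-ol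
Product: 21 (3R,3aS,4R,8aR)-6,8a-dimethyl-3-(propan-2-yl)-1,2,3,3a,4,5,8,8a-octahydroazulene-3,4-diol
Conditions: Cp2TiCl2 (20 mol %), Mn, 2,4,6-collidine hydrochloride, 1,4-cyclohexadiene, THF, rt
Reagents that add atoms: none
Why: Reductive epoxide opening by trivalent titanium (formed from Cp2TiCl2 and Mn), of the type known to turn 2,3-epoxy alcohols into 1,3-diols: the C3a–O bond is cleaved homolytically to the tertiary C-3a radical, which should take a hydrogen atom from 1,4-cyclohexadiene on the face opposite the 4-titanoxy, 3-hydroxy and 8a-methyl groups, giving H-3a trans to the methyl group (3aS) and leaving O-4 in place (4R).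

Step 12
Reactants: 21 (3R,3aS,4R,8aR)-6,8a-dimethyl-3-(propan-2-yl)-1,2,3,3a,4,5,8,8a-octahydroazulene-3,4-diol, 22 4-methoxybenzoic acid
Product: 23 [(3R,3aS,4S,8aR)-3-hydroxy-6,8a-dimethyl-3-(propan-2-yl)-1,2,3,3a,4,5,8,8a-octahydroazulen-4-yl] 4-methoxybenzoate
Conditions: PPh3, DIAD, 22, toluene, 0 °C → rt
Reagents that add atoms: 4-methoxybenzoic acid (22), COc1ccc(C(=O)O)cc1
Why: Mitsunobu esterification: the secondary 4-hydroxyl is activated as the oxyphosphonium ion and displaced by 4-methoxybenzoate with inversion (4R to 4S), while the tertiary 3-hydroxyl is not activated and, being on the same face as the leaving group, cannot displace it.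

**Compound list**
1 | pent-3-yn-1-ol | CC#CCCO | starting material
2 | 5-bromopent-2-yne | CC#CCCBr | intermediate
3 | but-3-en-2-one | CC(=O)C=C | starting material
4 | pent-3-ynylmagnesium bromide | CC#CCC[Mg]Br | intermediate
5 | 3-methyloct-1-en-6-yn-3-ol (racemic) | C=CC(C)(O)CCC#CC | intermediate
6 | (Z)-5-ethenyl-2-ethylidene-5-methyloxolane (racemic) | C/C=C1/CCC(C)(C=C)O1 | intermediate
7 | 2,5-dimethylcyclohept-4-en-1-one (racemic) | CC1CC=C(C)CCC1=O | intermediate
8 | (R)-1-phenylethanamine | C[C@@H](N)c1ccccc1 | starting material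
9 | acrylonitrile | C=CC#N | starting material
10 | N-[(1R)-1-phenylethyl]imine of 7 (mixture at ring C-2 and C=N) | CC1CC=C(C)CCC1=N[C@H](C)c1ccccc1 | intermediate
11 | N-[(1R)-1-phenylethyl]imine of 12 | N#CCC[C@]1(C)CC=C(C)CCC1=N[C@H](C)c1ccccc1 | intermediate
12 | 3-[(1R)-1,4-dimethyl-7-oxocyclohept-3-en-1-yl]propanenitrile | N#CCC[C@]1(C)CC=C(C)CCC1=O | intermediate
13 | (7R)-7-(2-cyanoethyl)-4,7-dimethylcyclohepta-1,4-dien-1-yl trifluoromethanesulfonate | N#CCC[C@]1(C)CC=C(C)CC=C1OS(=O)(=O)C(F)(F)F | intermediate
14 | (8aR)-6,8a-dimethyl-2,5,8,8a-tetrahydroazulen-3(1H)-imine | N=C1CC[C@]2(C)CC=C(C)CC=C12 | intermediate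
15 | (8aR)-6,8a-dimethyl-2,5,8,8a-tetrahydroazulen-3(1H)-one | O=C1CC[C@]2(C)CC=C(C)CC=C12 | intermediate
16 | (3S,8aR)-6,8a-dimethyl-1,2,3,5,8,8a-hexahydroazulen-3-ol (hydroxyl cis to 8a-methyl) | O[C@H]1CC[C@]2(C)CC=C(C)CC=C12 | intermediate
17 | (3S,3aR,4R,8aR)-3a,4-epoxy-6,8a-dimethyl-1,2,3,3a,4,5,8,8a-octahydroazulen-3-ol (epoxide oxygen cis to 3-hydroxyl and 8a-methyl) | O[C@H]1CC[C@]2(C)CC=C(C)C[C@H]3O[C@@]123 | intermediate
18 | (3aS,4R,8aR)-3a,4-epoxy-6,8a-dimethyl-2,3a,4,5,8,8a-hexahydroazulen-3(1H)-one | O=C1CC[C@]2(C)CC=C(C)C[C@H]3O[C@@]123 | intermediate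
19 | isopropylmagnesium chloride | CC(C)[Mg]Cl | starting material
20 | (3R,3aS,4R,8aR)-3a,4-epoxy-6,8a-dimethyl-3-(propan-2-yl)-1,2,3,3a,4,5,8,8a-octahydroazulen-3-ol (hydroxyl, epoxide oxygen and 8a-methyl on one face) | CC(C)[C@]1(O)CC[C@]2(C)CC=C(C)C[C@H]3O[C@@]123 | intermediate
21 | (3R,3aS,4R,8aR)-6,8a-dimethyl-3-(propan-2-yl)-1,2,3,3a,4,5,8,8a-octahydroazulene-3,4-diol (trans ring fusion, both hydroxyls cis to 8a-methyl) | CC(C)[C@]1(O)CC[C@]2(C)CC=C(C)C[C@@H](O)[C@@H]12 | intermediate
22 | 4-methoxybenzoic acid | COc1ccc(C(=O)O)cc1 | starting material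
23 | fertidin, [(3R,3aS,4S,8aR)-3-hydroxy-6,8a-dimethyl-3-(propan-2-yl)-1,2,3,3a,4,5,8,8a-octahydroazulen-4-yl] 4-methoxybenzoate | COc1ccc(C(=O)O[C@H]2CC(C)=CC[C@@]3(C)CC[C@@](O)(C(C)C)[C@H]23)cc1 | target

Total step count: 12
Longest linear sequence: 12 steps (1 → 23; compounds 3, 8, 9, 19 and 22 are purchased).

**Steps most likely to fail**

Step 6. The alkenylpalladium may be reduced before it inserts the nitrile, and at the reaction temperature the amine may move the C3a=C4 double bond of the product into conjugation with C6=C7. The fallback sets out from 13 and comes back at 15. The nitrile of 13 is reduced with i-Bu2AlH (toluene, −78 °C, then dilute acid) to (7R)-4,7-dimethyl-7-(3-oxopropyl)cyclohepta-1,4-dien-1-yl trifluoromethanesulfonate F1. Intramolecular Nozaki–Hiyama–Kishi coupling of the alkenyl triflate with the aldehyde (CrCl2, NiCl2 cat., DMF, rt) closes the five-membered ring to (8aR)-6,8a-dimethyl-1,2,3,5,8,8a-hexahydroazulen-3-ol F2, expected as a mixture of C-3 epimers. Oxidation with MnO2 (CH2Cl2, rt) gives 15.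

Step 11. Hydrogen-atom transfer to the planar C-3a radical may take place on the wrong face, or the radical may be trapped by a second trivalent titanium and lose a neighbouring oxygen by β-elimination. The fallback sets out from 20 and comes back at 21. Meinwald rearrangement of the epoxide with BF3·OEt2 (CH2Cl2, −78 °C), in which hydride shifts from C-4 to C-3a anti to the departing oxygen, should give (3R,3aR,8aR)-3-hydroxy-6,8a-dimethyl-3-(propan-2-yl)-2,3,3a,5,8,8a-hexahydroazulen-4(1H)-one F3 with H-3a already trans to the methyl group. Narasaka–Prasad reduction (Et2BOMe, NaBH4, THF/MeOH, −78 °C) then gives the syn-diol 21.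

Step 12. Activation of the hindered 4-hydroxyl may be slow, and E2 elimination toward C-5 may overtake substitution. The fallback sets out from 21 and comes back at 23. Dess–Martin oxidation of the secondary alcohol gives the same ketol F3. Evans–Saksena reduction with Me4NBH(OAc)3 (MeCN/AcOH, −20 °C) delivers hydride from the face of the 3-hydroxyl group and should give jaeschkeanadiol, (3R,3aS,4S,8aR)-6,8a-dimethyl-3-(propan-2-yl)-1,2,3,3a,4,5,8,8a-octahydroazulene-3,4-diol F4. Acylation of its secondary hydroxyl with 4-methoxybenzoyl chloride (pyridine, DMAP, CH2Cl2) gives 23.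

**Further compounds**
F1 | step 6 | (7R)-4,7-dimethyl-7-(3-oxopropyl)cyclohepta-1,4-dien-1-yl trifluoromethanesulfonate | O=CCC[C@]1(C)CC=C(C)CC=C1OS(=O)(=O)C(F)(F)F
F2 | step 6 | (8aR)-6,8a-dimethyl-1,2,3,5,8,8a-hexahydroazulen-3-ol (C-3 epimers) | OC1CC[C@]2(C)CC=C(C)CC=C12
F3 | step 11 | (3R,3aR,8aR)-3-hydroxy-6,8a-dimethyl-3-(propan-2-yl)-2,3,3a,5,8,8a-hexahydroazulen-4(1H)-one | CC(C)[C@]1(O)CC[C@]2(C)CC=C(C)CC(=O)[C@@H]12
F4 | step 12 | jaeschkeanadiol, (3R,3aS,4S,8aR)-6,8a-dimethyl-3-(propan-2-yl)-1,2,3,3a,4,5,8,8a-octahydroazulene-3,4-diol | CC(C)[C@]1(O)CC[C@]2(C)CC=C(C)C[C@H](O)[C@@H]12
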